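A direct plan would alkylate 1,3-dithiane with farnesyl bromide, extend it to the dithianyl ynone A1, and build the resorcinol ring on it by Diels–Alder benzannulation with a 1-methoxy-1,3-bis(silyloxy)diene to give aryl ketone A2.
It would then silylate both phenols, hydrolyse the thioacetal to the protected 1,2-dione A3, desilylate so that the racemic hemiketal A4 closes, and last crystallise one C2 epimer as a quinine salt.
Weakest steps:
(a) the benzannulation, which would spend about five steps on a benzene ring that is sold ready-made as a resorcinol ketone;
(b) the silylation, thioacetal hydrolysis and desilylation, three operations that form no skeletal bond;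
(c) the setting of C2, which would form without control and be corrected afterwards by a crystallisation-driven epimerisation whose feasibility and sense cannot be predicted.

**Retrosynthetic overview**
The route cuts the C2–C1′ bond at the fully substituted hemiketal carbon C2 of ring B (the furanone), the carbon that carries O1, the free hydroxyl, the C3 carbonyl and the farnesyl CH2.
A C8 nucleophile (the doubly ketal-protected 2,6-dihydroxybenzofuran-3(2H)-one 4) and a C15 electrophile (farnesyl carbonate 6) are joined by a palladium-catalysed asymmetric allylic alkylation that makes this carbon and its configuration in one stereoconvergent operation.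
Ring A is bought as 2′,4′-dihydroxyacetophenone; ring B closes first, by hemiacetalisation of the arylglyoxal, before the chain is present.
No arene is built and no thioacetal or silyl group is used; C2 is set under catalyst control as a configurationally locked ketal and is unmasked in the last step without breaking a bond to C2.

Key step: step 4

Assumption: the free hemiketal is taken to keep its C2 configuration under cold, base-free, weakly acidic conditions, where ring–chain tautomerism through the open 1,2-dione should be slowest.
Assumption: the (S,S) ligand is taken to give the needed face by analogy with cyclic ketone enolates; its mirror image would be used if the sense proved opposite.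

"Farnesyl" means (2E,6E)-3,7,11-trimethyldodeca-2,6,10-trien-1-yl throughout.

Step 1
Reactants: 1 2′,4′-dihydroxyacetophenone
Product: 3 2,6-dihydroxy-1-benzofuran-3(2H)-one (racemic cyclic hemiacetal), via arylglyoxal 2 (not isolated)
Conditions: SeO2 (1.1 equiv), 1,4-dioxane/H2O (20:1), 90 °C; filtration through Celite; toluene azeotrope
Reagents that add atoms: selenium dioxide, O=[Se]=O
Why: Riley oxidation of the enolisable methyl ketone to the arylglyoxal 2, whose ortho hydroxyl should add to the aldehyde (5-exo-trig hemiacetalisation) and close ring B; the C2 centre forms racemic and is erased at the enolate stage of step 4.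

Step 2
Reactants: 3 2,6-dihydroxy-1-benzofuran-3(2H)-one
Product: 4 2,6-bis[(2-methoxypropan-2-yl)oxy]-1-benzofuran-3(2H)-one (racemic)
Conditions: 2-methoxypropene (6 equiv), PPTS (5 mol %), CH2Cl2, 0 °C; Et3N quench; Et3N-deactivated silica
Reagents that add atoms: 2-methoxypropene, C=C(C)OC
Why: Acid-catalysed addition of the phenol and of the anomeric hydroxyl to the enol ether (mixed ketal formation) should cap both oxygens in one operation with base-stable groups that, unlike silyl or acyl groups, cannot migrate from O2 to O3 in the later enolate.

Step 3
Reactants: 5 (2E,6E)-farnesol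
Product: 6 (2E,6E)-farnesyl methyl carbonate
Conditions: ClCO2Me (1.3 equiv), pyridine (2 equiv), CH2Cl2, 0 °C
Reagents that add atoms: methyl chloroformate, COC(=O)Cl
Why: O-acylation of the primary allylic alcohol with a chloroformate leaves the three alkenes untouched and gives an allylic carbonate that releases its own base on ionisation.

Step 4
Reactants: 4 2,6-bis[(2-methoxypropan-2-yl)oxy]-1-benzofuran-3(2H)-one; 6 (2E,6E)-farnesyl methyl carbonate
Product: 8 (S)-2-farnesyl-2,6-bis[(2-methoxypropan-2-yl)oxy]-1-benzofuran-3(2H)-one, via benzofuran-3-olate 7 (not isolated)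
Conditions: Pd2(dba)3·CHCl3 (2.5 mol %), (1S,2S)-N,N′-bis[2-(diphenylphosphino)benzoyl]cyclohexane-1,2-diamine (7.5 mol %), 6 (1.2 equiv), degassed toluene, 0 °C → rt
Reagents that add atoms: none
Why: Tsuji–Trost asymmetric allylic alkylation: zerovalent palladium ionises carbonate 6 to a cationic η3-farnesyl complex of divalent palladium with loss of CO2, the released methoxide removes the acidic C2–H of 4 (flanked by the C3 ketone and two oxygens) to give the aromatic 3-oxidobenzofuran 7, and 7 attacks the unsubstituted allyl terminus from outside the metal to form the C2–C1′ bond. The closest known reaction types are the palladium-catalysed asymmetric allylation of α-oxygenated ketone enolates and of 2-substituted benzofuran-3(2H)-ones to tetrasubstituted carbons, and the linear-selective asymmetric prenylation and geranylation of 3-substituted oxindoles with diamine-derived bisphosphine ligands. No ring is closed; a C8 and a C15 fragment are joined at the most hindered carbon of the target. C2, the only stereocentre, is set by the catalyst: the racemic C2 of 4 is erased in planar 7, and the chiral pocket of the ligand should tell apart its enantiotopic faces because the two edges at C2 differ strongly (ring oxygen and arene against the bulky ketal oxygen substituent). The step needs C- over O-allylation (an O-farnesyl enol ether would re-ionise under zerovalent palladium and drain to the ketone), attack at CH2 and not at the disubstituted terminus (favoured by the fully substituted nucleophilic carbon and tuned by ligand and solvent), retention of the 2E geometry (syn–anti exchange would need palladium σ-bonded to a tertiary carbon) and alkylation at C2 and not C3 (the ketal group on O2 cannot shift to O3).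

Step 5
Reactants: 8 (S)-2-farnesyl-2,6-bis[(2-methoxypropan-2-yl)oxy]-1-benzofuran-3(2H)-one
Product: 9 (R)-2-farnesyl-2,6-dihydroxy-1-benzofuran-3(2H)-one (target)
Conditions: AcOH/THF/H2O (1:2:1), 0 °C; cold MTBE/water partition without base; Na2SO4; concentrate below 20 °C
Reagents that add atoms: none
Why: Mild acid hydrolysis of the two mixed ketals ionises each on its isopropylidene side (tertiary oxocarbenium), so no bond to C2 is broken and its arrangement is kept, while the chain alkenes are inert to cold acetic acid; the descriptor changes from S to R only because the CIP ranking of the two oxygens at C2 is exchanged when the ketal group is replaced by hydrogen.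

**Compound list**

1 | 2′,4′-dihydroxyacetophenone | CC(=O)c1ccc(O)cc1O | starting material
2 | (2,4-dihydroxyphenyl)glyoxal | O=CC(=O)c1ccc(O)cc1O | intermediate
3 | 2,6-dihydroxy-1-benzofuran-3(2H)-one (racemic) | OC1Oc2cc(O)ccc2C1=O | intermediate
4 | 2,6-bis[(2-methoxypropan-2-yl)oxy]-1-benzofuran-3(2H)-one (racemic) | COC(C)(C)OC1Oc2cc(OC(C)(C)OC)ccc2C1=O | intermediate
5 | (2E,6E)-farnesol | CC(C)=CCC/C(C)=C/CC/C(C)=C/CO | starting material
6 | (2E,6E)-farnesyl methyl carbonate | CC(C)=CCC/C(C)=C/CC/C(C)=C/COC(=O)OC | intermediate
7 | 2,6-bis[(2-methoxypropan-2-yl)oxy]-1-benzofuran-3-olate (anion, paired with the cationic farnesyl palladium complex) | COC(C)(C)Oc1oc2cc(OC(C)(C)OC)ccc2c1[O-] | intermediate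
8 | (S)-2-farnesyl-2,6-bis[(2-methoxypropan-2-yl)oxy]-1-benzofuran-3(2H)-one | CC(C)=CCC/C(C)=C/CC/C(C)=C/C[C@@]1(OC(C)(C)OC)Oc2cc(OC(C)(C)OC)ccc2C1=O | intermediate
9 | (R)-2-farnesyl-2,6-dihydroxy-1-benzofuran-3(2H)-one | CC(C)=CCC/C(C)=C/CC/C(C)=C/C[C@@]1(O)Oc2cc(O)ccc2C1=O | target

Total step count: 5. Longest linear sequence: 4 steps (1 → 3 → 4 → 8 → 9).

**Steps most likely to fail**

Step 4. The catalyst may discriminate the faces of the flat enolate poorly, the enolate may attack the substituted allyl terminus, or syn–anti exchange in the allyl complex may erode the 2E geometry. The fallback would set out from 4. Alkylation of its enolate with commercial (2E,6E)-farnesyl bromide (K2CO3, acetone, rt; SN2 at the primary allylic carbon keeps connectivity and geometry) should give racemic 2-farnesyl-2,6-bis[(2-methoxypropan-2-yl)oxy]-1-benzofuran-3(2H)-one F1. The enantiomers of this configurationally locked bis-ketal would be separated by preparative supercritical fluid chromatography on a chiral stationary phase, and the (S) enantiomer is 8, where the route is rejoined.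

Step 5. The liberated hemiketal may lose configuration by acid-catalysed ring–chain tautomerism, or exchange may occur at the ketal carbon in the aqueous acid. The fallback would set out from 3 and unmask oxidatively under neutral conditions. Both hydroxyls of 3 would be etherified with 4-methoxybenzyl 2,2,2-trichloroacetimidate (cat. camphorsulfonic acid, CH2Cl2, 0 °C) to give 2,6-bis[(4-methoxybenzyl)oxy]-1-benzofuran-3(2H)-one F2. Farnesylation of F2 with 6 under the conditions of step 4 should give (R)-2-farnesyl-2,6-bis[(4-methoxybenzyl)oxy]-1-benzofuran-3(2H)-one F3. DDQ (2.5 equiv) in CH2Cl2/pH 7 phosphate buffer at 0 °C would then remove both benzyl groups as 4-methoxybenzaldehyde and come back at 9.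

Step 2. The open-chain glyoxal tautomer, or only one of the two hydroxyls, may be captured, and the labile aryl ketal may hydrolyse on handling. The fallback would set out from 3 and first lock the ring form as silyl ethers. Hexamethyldisilazane (cat. Me3SiCl, MeCN, rt) should give 2,6-bis(trimethylsilyloxy)-1-benzofuran-3(2H)-one F4. Aprotic transketalisation of F4 with 2,2-dimethoxypropane and catalytic Me3SiOTf (CH2Cl2, −78 °C, pyridine quench) would exchange each silyl group for the methoxypropyl ketal and come back at 4.

**Further compounds**

F1 | step 4 | racemic 2-farnesyl-2,6-bis[(2-methoxypropan-2-yl)oxy]-1-benzofuran-3(2H)-one | CC(C)=CCC/C(C)=C/CC/C(C)=C/CC1(OC(C)(C)OC)Oc2cc(OC(C)(C)OC)ccc2C1=O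
F2 | step 5 | 2,6-bis[(4-methoxybenzyl)oxy]-1-benzofuran-3(2H)-one (racemic) | COc1ccc(COC2Oc3cc(OCc4ccc(OC)cc4)ccc3C2=O)cc1
F3 | step 5 | (R)-2-farnesyl-2,6-bis[(4-methoxybenzyl)oxy]-1-benzofuran-3(2H)-one | CC(C)=CCC/C(C)=C/CC/C(C)=C/C[C@@]1(OCc2ccc(OC)cc2)Oc2cc(OCc3ccc(OC)cc3)ccc2C1=O
F4 | step 2 | 2,6-bis(trimethylsilyloxy)-1-benzofuran-3(2H)-one (racemic) | C[Si](C)(C)OC1Oc2cc(O[Si](C)(C)C)ccc2C1=O
A1 | direct plan | 1-(2-farnesyl-1,3-dithian-2-yl)prop-2-yn-1-one | CC(C)=CCC/C(C)=C/CC/C(C)=C/CC1(SCCCS1)C(=O)C#C
A2 | direct plan | (2,4-dihydroxyphenyl)(2-farnesyl-1,3-dithian-2-yl)methanone | CC(C)=CCC/C(C)=C/CC/C(C)=C/CC1(SCCCS1)C(=O)c1ccc(O)cc1O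
A3 | direct plan | (4E,8E)-1-[2,4-bis(tert-butyldimethylsilyloxy)phenyl]-5,9,13-trimethyltetradeca-4,8,12-triene-1,2-dione | CC(C)=CCC/C(C)=C/CC/C(C)=C/CC(=O)C(=O)c1ccc(O[Si](C)(C)C(C)(C)C)cc1O[Si](C)(C)C(C)(C)C
A4 | direct plan | racemic 2-farnesyl-2,6-dihydroxy-1-benzofuran-3(2H)-one | CC(C)=CCC/C(C)=C/CC/C(C)=C/CC1(O)Oc2cc(O)ccc2C1=O
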